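The target forms from starting material, fed over 2.0 min, by way of an open intermediate that the capture agent may intercept.

| flask | starting material | capture agent | remark | time |
|---|---|---|---|---|
| spring | 0.050 M (fed, over 2.0 min) | 0.0015 M | run made earlier; the fed solution adds 0.20 times the starting volume |  |
| noon | 0.050 M (fed, over 2.0 min) | 0.018 M | run made earlier; the fed solution adds 0.20 times the starting volume |  |
| ash | 0.050 M (fed, over 2.0 min) | 0.00100 M | the fed solution adds 0.20 times the starting volume | 5.0 min |
| alder | 0.050 M (fed, over 2.0 min) | 0.00200 M | the fed solution adds 0.20 times the starting volume | 5.0 min |
| cedar | 0.050 M (fed, over 2.0 min) | 0.00400 M | the fed solution adds 0.20 times the starting volume | 5.0 min |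
| elm | 0.050 M (fed, over 2.0 min) | 0.00800 M | the fed solution adds 0.20 times the starting volume | 5.0 min |
| maple | 0.050 M (fed, over 2.0 min) | 0.0150 M | the fed solution adds 0.20 times the starting volume | 5.0 min |

| run | time / min | target / % | starting material / % |
|---|---|---|---|
| spring | 0.333 | 0 | 16 |
| spring | 1.00 | 6 | 44 |
| spring | 2.00 | 20 | 76 |
| spring | 2.50 | 31 | 67 |
| spring | 4.00 | 53 | 40 |
| spring | 5.00 | 60 | 31 |
| noon | 0.833 | 5 | 34 |
| noon | 1.50 | 11 | 63 |
| noon | 2.50 | 30 | 62 |
| noon | 3.00 | 39 | 52 |
| noon | 4.00 | 51 | 42 |
| noon | 5.00 | 61 | 31 |

(each reading ± 1.5 percentage points)

- amounts are per litre of the starting volume; all of the dose is in the solution fed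
- the earlier runs were read with a standard deviation of 1.5 percentage points
- what may be going on: starting material <-> open intermediate; open intermediate -> target; open intermediate + capture agent -> trapped intermediate; target <-> isomer of the product
- "hardly changes" means that all values lie within two and a half points (for a concentration: within two and a half percent of the largest)
- percentages count the whole charge, also what has not yet gone in

1. amount of target at the end, in percent of the starting material charged for ash, alder, cedar, elm, maple, in this order
2. the shape of the row from first to last (rises all the way / rises, then falls / falls all the way / hardly changes / falls, then rises)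

The noon run held 12.0 times the capture agent of the spring run, 0.018 M against 0.0015 M. That is a third of the starting material charged, yet target at 5.00 min reads 61 % at noon and 60 % in spring.

The charge of capture agent is the wrong measure. Take the open intermediate as held at a quasi-steady state: each molecule leaves by one of two exits, and trapped over formed product is κc. Here c is the capture agent as charged and κ is a selectivity factor per molar of charge: the ratio of the capture rate constant to the rate constant towards target, divided by the mean dilution by the feed, a dilution that reaches 1.20 once the feed is in.

The readings bound κ. Spring minus noon is −1 percentage point, and two standard deviations of that difference raise the possible loss to 3.2 points. Spread over the 0.0165 M between the runs, this gives the capture limit κ_max = 3.28 M⁻¹. At that limit the noon run diverts 5.90 % of the open intermediate, less than the share its charge of capture agent could take.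

Across the new row, from 0.00100 M to 0.0150 M, the same limit allows a fall of 2.8 points. That sits at the edge of what counts as hardly changes, while the central reading shows no loss, so this reckoning expects a nearly flat row.

The forecast, holding that “trapping does not compete measurably”, gave 60.5 %, 60.5 %, 60.5 %, 60.5 % and 60.5 %, shape hardly changes.

The flasks give 60.2 %, 60.2 %, 60.1 %, 60.0 % and 59.9 %, shape hardly changes.

    starting material ⇌ open intermediate (K = 2.20, k = 0.310 min⁻¹)
    open intermediate → target (k = 7.20 min⁻¹)
    open intermediate + capture agent → trapped intermediate (k = 2.70 M⁻¹ min⁻¹)
    target ⇌ isomer of the product (K = 3.60, k = 0.0580 min⁻¹)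

Through the feed, to 2.00 min, starting material in maple built up to 74.9 % while open intermediate, standing at 2.99 %, passed on to target; after the feed, starting material fell to 30.1 % by 5.00 min and target kept passing into isomer of the product, 8.35 % by then. Trapped intermediate over target plus isomer, per molar of charge, gives κ = 0.317 M⁻¹ in maple and 0.317 M⁻¹ in ash, below the limit 3.28 M⁻¹, which puts the diverted share in maple at 0.475 %, with trapped intermediate at 0.324 %.

The data were computed with made-up constants, noise included.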